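**Plan**
1. The retrosynthesis first puts oxygen back on C11 and C17 and unsaturation back at C5=C6 and C8=C9, then cuts C9–C10 and C7–C8, the two bonds of ring B that one [4+2] cycloaddition forms.
2. This leaves fragment 1, a ring A 1-vinylcyclohexene (diene C10=C5–C6=C7, cut further at C5–C6 and C4–C18), and fragment 2, an ynone holding C8, C9, C17 and the whole C11–C16 chain (cut at C9–C11).
3. The enabling feature: C11 can carry a carbonyl conjugated to C8≡C9, and the C18 oxygen on C4 lies 1,3 to C10 on the ring A face from which C9 must arrive, so one magnesium can bridge the C18 alkoxide and the C11 carbonyl oxygen.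
4. Forward: ring A is bought as 2,6-dimethylcyclohexanone and becomes fragment 1 by hydroxymethylation, enol triflate formation and vinyl coupling; an acyl Sonogashira coupling gives fragment 2; step 9 closes ring B and delivers the complete chain; six steps then adjust oxidation levels.
5. Stereochemistry: C4 by catalyst control (step 2); C13 from (R)-3-methylglutaric acid monomethyl ester; C10 from C4 through the magnesium bridge; C5 by hydroxyl-directed hydrogenation; C9 by protonation of a dienolate anti to the C20 methyl.

Key step: step 9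

Numbering: labdane numbering is used. Ring A is C1–C5 and C10, ring B is C5–C10, C17 is on C8, C18 is the 4α-CH2O group, C19 and C20 are the methyls on C4 and C10, and C16 is the methyl on C13.

Assumption: which antipode of the bipyridine ligand gives (2S)-3 from this fully aliphatic enol silane cannot be read from simpler substrates. The antipode that does so is used, and the configuration of 3 is to be proven by correlation before step 3. Commercial 1 is a cis/trans mixture, which is without consequence because C6 of 3 and 4 becomes sp2 in step 4.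

**Route**

Step 1
Reactants: 1 2,6-dimethylcyclohexan-1-one
Product: 2 [(2,6-dimethylcyclohex-1-en-1-yl)oxy]trimethylsilane
Conditions: TMSOTf, Et3N, CH2Cl2, 0 → 23 °C
Reagents that add atoms: trimethylsilyl trifluoromethanesulfonate, C[Si](C)(C)OS(=O)(=O)C(F)(F)F
Why: Soft enolisation with O-silylation (silyl enol ether formation) should be clean because both α-carbons are CH(CH3) groups, so only one enol ether can form.

Step 2
Reactants: 2 [(2,6-dimethylcyclohex-1-en-1-yl)oxy]trimethylsilane
Product: 3 (2S)-2-(hydroxymethyl)-2,6-dimethylcyclohexan-1-one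
Conditions: aq. HCHO (35%), Sc(OTf)3 (10 mol %), enantiopure 6,6'-bis(1-hydroxy-2,2-dimethylpropyl)-2,2'-bipyridine (12 mol %), DME/H2O 9:1, −20 °C
Reagents that add atoms: formaldehyde, C=O
Why: This is a catalytic enantioselective Mukaiyama aldol reaction with aqueous formaldehyde, a known route to α-hydroxymethyl ketones with a quaternary α-carbon; the chiral scandium complex selects the enolate face and so sets the centre that becomes C4, while the C6 methine remains a mixture that step 4 erases.

Step 3
Reactants: 3 (2S)-2-(hydroxymethyl)-2,6-dimethylcyclohexan-1-one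
Product: 4 (2S)-2-{[tert-butyl(dimethyl)silyl]oxymethyl}-2,6-dimethylcyclohexan-1-one
Conditions: TBSCl, imidazole, DMF, 23 °C
Reagents that add atoms: tert-butyldimethylsilyl chloride, CC(C)(C)[Si](C)(C)Cl
Why: Silyl ether formation on the unhindered primary alcohol masks it so that base and triflating agent in step 4 meet only the ketone.

Step 4
Reactants: 4 (2S)-2-{[tert-butyl(dimethyl)silyl]oxymethyl}-2,6-dimethylcyclohexan-1-one
Product: 6 (6S)-6-{[tert-butyl(dimethyl)silyl]oxymethyl}-2,6-dimethylcyclohex-1-en-1-yl trifluoromethanesulfonate, via potassium enolate 5 (not isolated)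
Conditions: KN(SiMe3)2, THF, −78 → 0 °C; then PhNTf2, −78 → 23 °C
Reagents that add atoms: N-phenylbis(trifluoromethanesulfonimide), O=S(=O)(N(c1ccccc1)S(=O)(=O)C(F)(F)F)C(F)(F)F
Why: Enolate O-sulfonylation (enol triflate formation) is regiodefined because C6 bears the only α-hydrogen, and the quaternary centre cannot epimerise or eliminate.

Step 5
Reactants: 6 (6S)-6-{[tert-butyl(dimethyl)silyl]oxymethyl}-2,6-dimethylcyclohex-1-en-1-yl trifluoromethanesulfonate
Product: 7 tert-butyl{[(1R)-2-ethenyl-1,3-dimethylcyclohex-2-en-1-yl]methoxy}dimethylsilane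
Conditions: Bu3SnCH=CH2, Pd(PPh3)4 (5 mol %), LiCl, THF, 65 °C
Reagents that add atoms: tributyl(vinyl)stannane, C=C[Sn](CCCC)(CCCC)CCCC
Why: Stille coupling of an enol triflate with a vinylstannane forms C5–C6 and is well precedented for 2,6,6-trisubstituted cyclohexenyl triflates, LiCl allowing transmetalation after oxidative addition to zerovalent palladium.

Step 6
Reactants: 7 tert-butyl{[(1R)-2-ethenyl-1,3-dimethylcyclohex-2-en-1-yl]methoxy}dimethylsilane
Product: 8 [(1R)-2-ethenyl-1,3-dimethylcyclohex-2-en-1-yl]methanol (fragment 1)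
Conditions: Bu4NF, THF, 23 °C
Reagents that add atoms: none
Why: Fluoride-mediated desilylation frees the C18 hydroxyl needed as the anchor in step 9, and the diene is inert to fluoride.

Step 7
Reactants: 9 prop-2-yn-1-ol
Product: 10 prop-2-yn-1-yl 2,2-dimethylpropanoate
Conditions: PivCl, pyridine, CH2Cl2, 0 → 23 °C
Reagents that add atoms: pivaloyl chloride, CC(C)(C)C(=O)Cl
Why: Acylation of the primary alcohol installs at C17 an ester hindered enough to resist acyl transfer to a magnesium alkoxide in step 9, which later serves as the leaving group in step 12.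

Step 8
Reactants: 11 (3R)-5-methoxy-3-methyl-5-oxopentanoic acid; 10 prop-2-yn-1-yl 2,2-dimethylpropanoate
Product: 13 methyl (3R)-8-(2,2-dimethylpropanoyloxy)-3-methyl-5-oxooct-6-ynoate (fragment 2), via acid chloride 12 (not isolated)
Conditions: (COCl)2, DMF (cat.), CH2Cl2, 0 → 23 °C, evaporate; then 10, PdCl2(PPh3)2 (2 mol %), CuI (4 mol %), Et3N (1.2 equiv), THF, 23 °C
Reagents that add atoms: none
Why: Acyl Sonogashira coupling of an acid chloride with a terminal alkyne forms C9–C11 under near-neutral conditions; chloride formation at or below room temperature avoids anhydride-type exchange of the two chain ends, which would racemise C13.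

Step 9
Reactants: 8 [(1R)-2-ethenyl-1,3-dimethylcyclohex-2-en-1-yl]methanol (fragment 1); 13 methyl (3R)-8-(2,2-dimethylpropanoyloxy)-3-methyl-5-oxooct-6-ynoate (fragment 2)
Product: 15 methyl (4R,10S,13R)-18-hydroxy-11-oxo-17-(pivaloyloxy)labda-5,8-dien-15-oate, via bromomagnesium alkoxide 14 (not isolated)
Conditions: MeMgBr (1.0 equiv), PhMe, 0 °C; then 13, 23 → 60 °C; pH 7 buffer
Reagents that add atoms: none
Why: Proposed new method: the bromomagnesium alkoxide 14 should bind the C11 carbonyl oxygen of 13, so that a concerted but asynchronous [4+2] cycloaddition takes place inside a diene–magnesium–dienophile complex, with C7–C8 forming ahead of C9–C10. The closest known reaction types are Diels–Alder reactions of dienol magnesium alkoxides with acrylates and enones assembled on the metal, and thermal cycloadditions of 2,6,6-trisubstituted 1-vinylcyclohexenes with acetylenic esters and ketones; new here are the homoallylic position of the hydroxyl and the alkynone partner. Ring B closes as a cyclohexa-1,4-diene in a six-membered [4+2] closure that is bimolecular in the carbon framework and intramolecular only through the O–Mg–O bridge. The one new stereocentre, C10, is controlled by C4: the C18 oxygen lies on the α face and holds the dienophile there, so C9 adds anti to the C19 methyl and the C20 methyl is pushed to the β face. The step needs regioselectivity (C8 to C7, C9 to C10), which is secured by the polarisation of the ynone (β-carbon C8 to the unsubstituted terminus C7, charge build-up at the tertiary C10), by activation through the same magnesium, and by the bridge, which spans from C18 to the C11 oxygen only when C9 lies under C10. The C17 oxygen is kept as a pivalate and not used as an anchor because a link from C18 to C17 would have to bridge C5 and C8 across the new ring.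

Step 10
Reactants: 15 methyl (4R,10S,13R)-18-hydroxy-11-oxo-17-(pivaloyloxy)labda-5,8-dien-15-oate
Product: 16 methyl (4R,5R,10S,13R)-18-hydroxy-11-oxo-17-(pivaloyloxy)labd-8-en-15-oate
Conditions: H2 (1 atm), [Ir(cod)(PCy3)(py)]PF6 (5 mol %), CH2Cl2, 23 °C
Reagents that add atoms: none
Why: In this hydroxyl-directed homogeneous hydrogenation the cationic iridium complex binds the C18 hydroxyl and delivers hydrogen to the α face of the trisubstituted C5=C6 bond, giving 5α-H (trans ring fusion, anti to the C20 methyl), while the tetrasubstituted electron-poor C8=C9 bond and the allylic pivalate should be untouched.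

Step 11
Reactants: 16 methyl (4R,5R,10S,13R)-18-hydroxy-11-oxo-17-(pivaloyloxy)labd-8-en-15-oate
Product: 17 methyl (4R,5R,10S,13R)-18-acetoxy-11-oxo-17-(pivaloyloxy)labd-8-en-15-oate
Conditions: Ac2O, pyridine, DMAP (cat.), CH2Cl2, 23 °C
Reagents that add atoms: acetic anhydride, CC(=O)OC(C)=O
Why: Nucleophile-catalysed acetylation of the only free hydroxyl installs the C18 acetate of the target before a second hydroxyl appears at C11.

Step 12
Reactants: 17 methyl (4R,5R,10S,13R)-18-acetoxy-11-oxo-17-(pivaloyloxy)labd-8-en-15-oate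
Product: 19 methyl (4R,5R,9S,10S,13R)-18-acetoxy-11-oxolabd-8(17)-en-15-oate, via samarium dienolate 18 (not isolated)
Conditions: SmI2 (2.5 equiv), THF/MeOH, −78 °C
Reagents that add atoms: none
Why: Reductive elimination of a γ-acyloxy enone by divalent samarium expels pivalate to give the C11(O)=C9–C8=C17 dienolate, whose kinetic α-protonation at C9 from the α face, anti to the axial C20 methyl, should set 9α-H and leave the C8=C17 methylene; the unactivated acetate and methyl ester are inert.

Step 13
Reactants: 19 methyl (4R,5R,9S,10S,13R)-18-acetoxy-11-oxolabd-8(17)-en-15-oate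
Product: 20 methyl (4R,5R,9S,10S,13R)-18-acetoxy-11-hydroxylabd-8(17)-en-15-oate
Conditions: NaBH4, MeOH/THF, −20 → 0 °C; AcOH quench
Reagents that add atoms: none
Why: Borohydride reduction of the ketone spares both esters and the alkene, and the C11 configuration is irrelevant because the centre is removed in step 15; low temperature and an acidic quench are meant to keep the C11 alkoxide from closing onto the C15 ester.

Step 14
Reactants: 20 methyl (4R,5R,9S,10S,13R)-18-acetoxy-11-hydroxylabd-8(17)-en-15-oate
Product: 21 methyl (4R,5R,9S,10S,13R)-18-acetoxy-11-(phenoxycarbonothioyloxy)labd-8(17)-en-15-oate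
Conditions: PhOC(S)Cl, pyridine, DMAP (cat.), CH2Cl2, 23 °C
Reagents that add atoms: O-phenyl chlorothionoformate, S=C(Cl)Oc1ccccc1
Why: Thionocarbonate formation under neutral acylating conditions activates the hindered secondary alcohol for radical cleavage without base that could move the C8=C17 bond or epimerise C9.

Step 15
Reactants: 21 methyl (4R,5R,9S,10S,13R)-18-acetoxy-11-(phenoxycarbonothioyloxy)labd-8(17)-en-15-oate
Product: 22 methyl (4R,5R,9S,10R,13R)-18-acetoxylabd-8(17)-en-15-oate (CNP0322314.1)
Conditions: Bu3SnH (0.3 M), AIBN (cat.), PhMe, 100 °C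
Reagents that add atoms: none
Why: Barton–McCombie deoxygenation replaces the C11 oxygen by hydrogen through a secondary radical, and a high stannane concentration should trap it before the slow 3-exo attack on C8=C17; no stereocentre is touched.

**Compound list**
1 | 2,6-dimethylcyclohexan-1-one (cis/trans mixture) | CC1CCCC(C)C1=O | starting material
2 | [(2,6-dimethylcyclohex-1-en-1-yl)oxy]trimethylsilane (racemic at C6) | CC1CCCC(C)=C1O[Si](C)(C)C | intermediate
3 | (2S)-2-(hydroxymethyl)-2,6-dimethylcyclohexan-1-one (both C6 epimers) | O=C1C(C)CCC[C@@]1(C)CO | intermediate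
4 | (2S)-2-{[tert-butyl(dimethyl)silyl]oxymethyl}-2,6-dimethylcyclohexan-1-one (both C6 epimers) | O=C1C(C)CCC[C@@]1(C)CO[Si](C)(C)C(C)(C)C | intermediate
5 | potassium (6S)-6-{[tert-butyl(dimethyl)silyl]oxymethyl}-2,6-dimethylcyclohex-1-en-1-olate | [K+].[O-]C1=C(C)CCC[C@@]1(C)CO[Si](C)(C)C(C)(C)C | intermediate (not isolated)
6 | (6S)-6-{[tert-butyl(dimethyl)silyl]oxymethyl}-2,6-dimethylcyclohex-1-en-1-yl trifluoromethanesulfonate | FC(F)(F)S(=O)(=O)OC1=C(C)CCC[C@@]1(C)CO[Si](C)(C)C(C)(C)C | intermediate
7 | tert-butyl{[(1R)-2-ethenyl-1,3-dimethylcyclohex-2-en-1-yl]methoxy}dimethylsilane | C=CC1=C(C)CCC[C@@]1(C)CO[Si](C)(C)C(C)(C)C | intermediate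
8 | [(1R)-2-ethenyl-1,3-dimethylcyclohex-2-en-1-yl]methanol (fragment 1) | C=CC1=C(C)CCC[C@@]1(C)CO | intermediate
9 | prop-2-yn-1-ol | C#CCO | starting material
10 | prop-2-yn-1-yl 2,2-dimethylpropanoate | C#CCOC(=O)C(C)(C)C | intermediate
11 | (3R)-5-methoxy-3-methyl-5-oxopentanoic acid ((R)-3-methylglutaric acid monomethyl ester) | OC(=O)C[C@@H](C)CC(=O)OC | starting material
12 | methyl (3S)-5-chloro-3-methyl-5-oxopentanoate | ClC(=O)C[C@@H](C)CC(=O)OC | intermediate (not isolated)
13 | methyl (3R)-8-(2,2-dimethylpropanoyloxy)-3-methyl-5-oxooct-6-ynoate (fragment 2) | CC(C)(C)C(=O)OCC#CC(=O)C[C@@H](C)CC(=O)OC | intermediate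
14 | bromo{[(1R)-2-ethenyl-1,3-dimethylcyclohex-2-en-1-yl]methoxy}magnesium | C=CC1=C(C)CCC[C@@]1(C)CO[Mg]Br | intermediate (not isolated)
15 | methyl (4R,10S,13R)-18-hydroxy-11-oxo-17-(pivaloyloxy)labda-5,8-dien-15-oate (ring B cyclohexa-1,4-diene, C5=C6 and C8=C9) | CC(C)(C)C(=O)OCC1=C(C(=O)C[C@@H](C)CC(=O)OC)[C@@]2(C)CCC[C@@](C)(CO)C2=CC1 | intermediate
16 | methyl (4R,5R,10S,13R)-18-hydroxy-11-oxo-17-(pivaloyloxy)labd-8-en-15-oate (trans-decalin, 5α-H) | CC(C)(C)C(=O)OCC1=C(C(=O)C[C@@H](C)CC(=O)OC)[C@@]2(C)CCC[C@@](C)(CO)[C@@H]2CC1 | intermediate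
17 | methyl (4R,5R,10S,13R)-18-acetoxy-11-oxo-17-(pivaloyloxy)labd-8-en-15-oate | CC(C)(C)C(=O)OCC1=C(C(=O)C[C@@H](C)CC(=O)OC)[C@@]2(C)CCC[C@@](C)(COC(C)=O)[C@@H]2CC1 | intermediate
18 | diiodosamarium dienolate C11(O)=C9–C8=C17 of 19 | C=C1CC[C@H]2[C@](C)(COC(C)=O)CCC[C@]2(C)C1=C(O[Sm](I)I)C[C@@H](C)CC(=O)OC | intermediate (not isolated)
19 | methyl (4R,5R,9S,10S,13R)-18-acetoxy-11-oxolabd-8(17)-en-15-oate | C=C1CC[C@H]2[C@](C)(COC(C)=O)CCC[C@]2(C)[C@H]1C(=O)C[C@@H](C)CC(=O)OC | intermediate
20 | methyl (4R,5R,9S,10S,13R)-18-acetoxy-11-hydroxylabd-8(17)-en-15-oate (both C11 epimers) | C=C1CC[C@H]2[C@](C)(COC(C)=O)CCC[C@]2(C)[C@H]1C(O)C[C@@H](C)CC(=O)OC | intermediate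
21 | methyl (4R,5R,9S,10S,13R)-18-acetoxy-11-(phenoxycarbonothioyloxy)labd-8(17)-en-15-oate (both C11 epimers) | C=C1CC[C@H]2[C@](C)(COC(C)=O)CCC[C@]2(C)[C@H]1C(OC(=S)Oc1ccccc1)C[C@@H](C)CC(=O)OC | intermediate
22 | methyl (4R,5R,9S,10R,13R)-18-acetoxylabd-8(17)-en-15-oate (CNP0322314.1) | C=C1CC[C@H]2[C@](C)(COC(C)=O)CCC[C@]2(C)[C@H]1CC[C@@H](C)CC(=O)OC | target

**Step count and risks**
Total: 15 steps. Longest linear sequence: 13 steps (steps 1–6 and 9–15, from 1); fragment 2 takes 2 steps (7 and 8).

Steps most likely to fail: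

Step 9. The magnesium alkoxide, or bromide, may add in conjugate fashion to the ynone, or the metal bridge may be too loose, so that conversion is low or the dienophile is not held on the α face and C10 forms with poor facial selectivity. The fallback uses the known thermal cycloaddition without any template and sets out from silyl ether 7 and ynone 13. Heating the two in toluene at 110 °C in a sealed tube with a trace of BHT should give, with the same C8-to-C7 orientation, methyl (4R,10S,13R)-18-[tert-butyl(dimethyl)silyl]oxy-11-oxo-17-(pivaloyloxy)labda-5,8-dien-15-oate F1 together with its C10 epimer F2, little facial preference being expected. The two are separated by chromatography, and F1 is desilylated with HF·pyridine in THF at 0 °C, which returns to the route at 15.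

Step 2. The fully aliphatic tetrasubstituted enol silane may react slowly or with low facial discrimination, so that the quaternary centre is formed with insufficient enantiomeric purity. The fallback sets out from 2 and builds the centre by an enantioselective Tsuji allylation of the enol silane: diallyl carbonate, Pd2(dba)3, (S)-t-Bu-PHOX and catalytic Bu4N[Ph3SiF2] in THF at 25 °C should give (2S)-2,6-dimethyl-2-(prop-2-en-1-yl)cyclohexan-1-one F3. Isomerisation of the allyl group with RuHCl(CO)(PPh3)3 in toluene at 80 °C gives (2S)-2,6-dimethyl-2-[(1E)-prop-1-en-1-yl]cyclohexan-1-one F4. Ozonolysis (O3, CH2Cl2, −78 °C, then Me2S) gives (1S)-1,3-dimethyl-2-oxocyclohexane-1-carbaldehyde F5. Reduction of the aldehyde alone with NaBH4 in MeOH at −78 °C returns to the route at 3.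

Step 13. The new C11 hydroxyl may close onto the C15 methyl ester (δ-lactonisation) during reduction or work-up, which would block thioacylation and consume the ester. The fallback avoids any C11 alcohol and sets out from 19. Condensation with TsNHNH2 in MeOH at 40 °C gives the C11 tosylhydrazone of 19 F6. A Caglioti-type reduction with catecholborane in CHCl3 at 0 °C, followed by NaOAc·3H2O at 60 °C, should lose dinitrogen and sulfinate and return to the route directly at 22, steps 14 and 15 being skipped.

**Further compounds**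
F1 | step 9 | methyl (4R,10S,13R)-18-[tert-butyl(dimethyl)silyl]oxy-11-oxo-17-(pivaloyloxy)labda-5,8-dien-15-oate | CC(C)(C)C(=O)OCC1=C(C(=O)C[C@@H](C)CC(=O)OC)[C@@]2(C)CCC[C@@](C)(CO[Si](C)(C)C(C)(C)C)C2=CC1
F2 | step 9 | methyl (4R,10R,13R)-18-[tert-butyl(dimethyl)silyl]oxy-11-oxo-17-(pivaloyloxy)labda-5,8-dien-15-oate (C10 epimer of F1) | CC(C)(C)C(=O)OCC1=C(C(=O)C[C@@H](C)CC(=O)OC)[C@]2(C)CCC[C@@](C)(CO[Si](C)(C)C(C)(C)C)C2=CC1
F3 | step 2 | (2S)-2,6-dimethyl-2-(prop-2-en-1-yl)cyclohexan-1-one | O=C1C(C)CCC[C@@]1(C)CC=C
F4 | step 2 | (2S)-2,6-dimethyl-2-[(1E)-prop-1-en-1-yl]cyclohexan-1-one | O=C1C(C)CCC[C@@]1(C)/C=C/C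
F5 | step 2 | (1S)-1,3-dimethyl-2-oxocyclohexane-1-carbaldehyde | O=C1C(C)CCC[C@@]1(C)C=O
F6 | step 13 | methyl (4R,5R,9S,10S,13R)-18-acetoxy-11-[(4-methylbenzenesulfonyl)hydrazinylidene]labd-8(17)-en-15-oate | C=C1CC[C@H]2[C@](C)(COC(C)=O)CCC[C@]2(C)[C@H]1C(=NNS(=O)(=O)c1ccc(C)cc1)C[C@@H](C)CC(=O)OC
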